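Whatever target you find at the end is a leftover: what formation has put in and loss has not yet taken away. I reckon it with two mean pseudo-first-order constants in place of the real curves.

| setting | delta | flask |
|---|---|---|
| substrate | 0.025 M | 0.050 M |
| gas phase | 20 mM (held) | 20 mM (held) |
| remark | run made earlier |  |
| time |  | 40 h |

delta run (percent of the substrate charged)

| time / h | target / % |
|---|---|
| 2.00 | 3.4 |
| 4.00 | 7.6 |
| 6.00 | 9.0 |
| 8.00 | 13.3 |
| 10.0 | 13.6 |
| 12.0 | 11.7 |

(scatter of a reading: 1 percentage point)

- at the start none of the gas is dissolved
- the numbers in the tables scatter by 1 percentage point (one standard deviation)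
- reactions considered so far: dissolved gas + target -> over-reacted product; gas phase <-> dissolved gas; substrate + dissolved gas -> target; target -> over-reaction product; dissolved gas <-> dormant form; target <-> isomer of the product

* amount of target at 40 h, in percent of the substrate charged
* concentration of dissolved gas in solution at 4.0 h, in percent of saturation
* the change that raises the amount of target at 40 h, in percent of the substrate charged most ("none" if none brings more than 2 percentage points) (east / north-west / none)
* amount of target at 40 h, in percent of the substrate charged, after east

- east: doubling the saturation concentration of gas phase, all else as stated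
- north-west: doubling the transfer coefficient of the gas phase, all else as stated

The formation constant comes from the early slope of the delta run, and at the peak formation equals loss. That gives the loss constant, the mean first-order rate at which target disappears:

kf = target at 4.00 h / 4.00 h = 0.0190 h⁻¹

kl = kf · exp(−kf · 10.0 h) / 13.6% = 0.116 h⁻¹

c(target) / c(substrate, charged) = kf/(kl − kf) · (exp(−kf t) − exp(−kl t))

Now test each input. Taking kf from the 2.00 h reading gives 0.0170 h⁻¹ and 8.53% at 40 h. Taking the peak at 8.00 h gives 0.123 h⁻¹ and 8.41%. The charge drops out of these percentages, though your flask holds twice the delta charge and, at kf, asks for 0.950 mM h⁻¹ of gas.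

My number is 9.01%, with 46.8% of the substrate left. The curve check at 12.0 h gives 10.7% against the reading 11.7%. The weak point is the extrapolation: kf is read at 4.00 h of the delta run, where dissolved gas started from nothing, and is carried to 40 h. Watch the substrate.

The forecast gives 9% (4% to 15%), 70% (40% to 95%), none and 8% (3% to 15%), holding that the “target sits in quasi-steady state with the remaining substrate”.

    dissolved gas + target → over-reacted product (k = 6.20 L mol⁻¹ h⁻¹)
    gas phase ⇌ dissolved gas, rate k2*(csat - [dissolved gas]) (kL = 0.590 h⁻¹)
    substrate + dissolved gas → target (k = 2.70 L mol⁻¹ h⁻¹)
    target → over-reaction product (k = 6.50 × 10⁻⁵ h⁻¹)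
    dissolved gas ⇌ dormant form (K = 1.90, k = 0.0970 h⁻¹)
    target ⇌ isomer of the product (K = 16.0, k = 0.160 h⁻¹)

The flask gives 5.49% of target at 40 h. Its dissolved gas stands at 69.3% of saturation at 4.0 h. The best change is none: east moves the target by −3.5 percentage points, to 1.96%, and north-west moves it by −0.63 points. The flask's target stands below my reckoning, and its substrate is 18% against the reckoned 46.8%. On the neighbouring flask, stopped at 15 h, the same kf and kl give 11.3% of target, and that flask holds 10.9%. The reckoned substrate there is 75.2%, and the flask holds 57.7%.

(All runs were computed for substances that don't exist, and the scatter is random.)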